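**Plan**

1. Target numbering: C1 = ring alkene carbon bearing CH2OBz, C2 = ring =CH, C3 and C4 = CHOH, C5 = CHOAc, C6 = CHOBz. The retrosynthesis first removes the acyl groups, then cuts the cis-1,4 pair C3–O/C6–O back to a cyclohexa-1,3-diene (singlet oxygen), then cuts the ring bonds C3–C4 and C5–C6 in one [4+2] cycloaddition.
2. Enabling feature: the ring double bond C1=C2 lies between the two allylic carbinol carbons C6 and C3, and both of these are bonded to the cis-dioxygenated edge C5–C4. This is the pattern of a diene (C6–C1–C2–C3, with the exocyclic carbon on C1) joined to a cis-enediol. The diene is taken as C-6/C-5/C-4/C-3 of methyl coumalate (ester = future CH2OBz) and the enediol as vinylene carbonate.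
3. Forward order: the cycloaddition builds the carbocycle inside a 2-oxabicyclo[2.2.2]octene; the CO2 bridge (temporary ring) then leaves and gives a cis-dioxygenated cyclohexadiene. The ester is taken to CH2OBz, singlet oxygen brings in O-3 and O-6, and the acyl groups are placed last.
4. Stereochemistry: C4/C5 cis from the ring-locked (Z)-dienophile; C3 and C6 from singlet oxygen adding anti to the acetonide; absolute configuration from a lipase kinetic resolution that also differentiates O-3 from O-6; the acetate is put on O-5 by axial-selective orthoester opening.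

Key step: step 1

Remark on the chemistry: compounds 3 to 10 are racemic and are drawn and named as the enantiomer that step 7 carries forward; the lipase is assumed to follow the usual secondary-alcohol rule at C-7 of 10.

**Route**

Step 1
Reactants: 1 methyl coumalate (methyl 2-oxo-2H-pyran-5-carboxylate); 2 vinylene carbonate (1,3-dioxol-2-one)
Product: 3 methyl 7,8-(carbonyldioxy)-3-oxo-2-oxabicyclo[2.2.2]oct-5-ene-6-carboxylate (cis-carbonate; racemic endo/exo mixture)
Conditions: 2 (6 equiv, neat), BHT (cat.), 95 °C, sealed tube; excess 2 removed in vacuo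
Reagents that add atoms: none
Why: Concerted suprafacial [4+2] cycloaddition in which the pyrone diene C-3=C-4–C-5=C-6, made electron-poor by the lactone and the 5-ester, takes up the enediol-type alkene of 2 in the inverse-demand sense; the closest known reaction type is the thermal Diels–Alder reaction of 2-pyrones with vinylene carbonate and of coumalate esters with enol ethers. The step closes the six-membered carbocycle (future C1–C6) by cycloaddition across the pyrone termini, so that it arises as the carbocyclic ring of a 2-oxabicyclo[2.2.2]octene with the CO2 bridge as a temporary second ring. The two carbonate-bearing carbons (future C-4 and C-5) become cis because the (Z)-geometry of 2 is locked in its ring and the addition is suprafacial; the two bridgehead centres are fixed by the bicycle and disappear again in step 2. Regiochemistry does not arise because 2 is symmetrical, and endo/exo selectivity is not needed because both adducts give the same diene. What is needed is mono-addition without premature loss of CO2, which the moderate temperature should secure because the diene formed after decarboxylation would otherwise add a second molecule of 2. No facial control is exerted, so 3 is racemic.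

Step 2
Reactants: 3 bicyclic lactone carbonate
Product: 4 methyl (3aR,7aS)-2-oxo-3a,7a-dihydro-1,3-benzodioxole-5-carboxylate (racemic)
Conditions: PhMe (0.02 M), BHT (cat.), 120 °C, sealed tube
Reagents that add atoms: none
Why: Retro-Diels–Alder extrusion of CO2 from the 2-oxabicyclo[2.2.2]oct-5-en-3-one should give the cyclohexa-1,3-diene with the two carbonate-bearing stereocentres untouched and the bridgehead ones erased, while high dilution and the absence of 2 should suppress a second cycloaddition.

Step 3
Reactants: 4 diene carbonate ester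
Product: 6 methyl (3aR,7aS)-2,2-dimethyl-3a,7a-dihydro-1,3-benzodioxole-5-carboxylate (racemic), via diene cis-diol 5 (not isolated)
Conditions: K2CO3 (0.2 equiv), MeOH, 0 °C; AcOH quench, evaporate; then Me2C(OMe)2, TsOH·H2O (cat.), acetone, 0 °C → rt
Reagents that add atoms: 2,2-dimethoxypropane, CC(C)(OC)OC
Why: Base-catalysed transesterification of the five-membered cyclic carbonate by methanol should be much faster than any attack on the conjugated ester, and the freed cis-diol should close to the cis-fused isopropylidene acetal (acetonide formation) without change at either stereocentre.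

Step 4
Reactants: 6 diene acetonide ester
Product: 7 [(3aR,7aS)-2,2-dimethyl-3a,7a-dihydro-1,3-benzodioxol-5-yl]methanol (racemic)
Conditions: i-Bu2AlH (2.5 equiv), CH2Cl2, −78 °C; aq. KNaC4H4O6 work-up
Reagents that add atoms: none
Why: Reduction of a conjugated ester with i-Bu2AlH stops at the allylic alcohol by 1,2-hydride delivery, and the acetonide and the diene are inert to it.

Step 5
Reactants: 7 dienyl alcohol
Product: 8 [(3aR,7aS)-2,2-dimethyl-3a,7a-dihydro-1,3-benzodioxol-5-yl]methyl benzoate (racemic)
Conditions: BzCl, pyridine, DMAP (cat.), CH2Cl2, 0 °C; used without storage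
Reagents that add atoms: benzoyl chloride, O=C(Cl)c1ccccc1
Why: Benzoylation of the primary alcohol under basic conditions (pyridine-mediated acylation) avoids the acid to which the dihydroarene acetonide is sensitive.

Step 6
Reactants: 8 diene benzoate
Product: 10 [(3aR,4S,7R,7aS)-4,7-dihydroxy-2,2-dimethyl-3a,4,7,7a-tetrahydro-1,3-benzodioxol-5-yl]methyl benzoate (racemic), via endoperoxide 9 (not isolated)
Conditions: O2, tetraphenylporphyrin (cat.), visible light, CH2Cl2, 0 °C; then thiourea, MeOH, rt
Reagents that add atoms: oxygen (as singlet oxygen), O=O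
Why: Singlet oxygen should add to the cisoid diene in a [4+2] cycloaddition on the convex face anti to the acetonide, which sets both new C–O bonds (C-4 and C-7) cis to each other and trans to the dioxolane, and thiourea then cleaves only the O–O bond with retention at both carbons.

Step 7
Reactants: 10 racemic diol
Product: 11 [(3aR,4S,7R,7aS)-7-(acetyloxy)-4-hydroxy-2,2-dimethyl-3a,4,7,7a-tetrahydro-1,3-benzodioxol-5-yl]methyl benzoate (single enantiomer)
Conditions: lipase from Burkholderia cepacia (immobilised), vinyl acetate, t-BuOMe, 30 °C, stopped near half conversion; chromatography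
Reagents that add atoms: vinyl acetate, CC(=O)OC=C
Why: Lipase-catalysed irreversible transesterification (enzymatic kinetic resolution by a serine hydrolase) should acetylate only the unhindered C-7 hydroxyl and, by the empirical secondary-alcohol rule for lipases (C-7a large, vinylic C-6 medium), only in the (7R) enantiomer, so that the (7S) diol stays unacylated and is removed, while the C-4 hydroxyl next to the fully substituted alkene carbon is not accepted.

Step 8
Reactants: 11 monoacetate
Product: 12 [(3aR,4S,7R,7aS)-7-(acetyloxy)-4-(benzoyloxy)-2,2-dimethyl-3a,4,7,7a-tetrahydro-1,3-benzodioxol-5-yl]methyl benzoate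
Conditions: BzCl, pyridine, DMAP, CH2Cl2, 0 °C → rt
Reagents that add atoms: benzoyl chloride, O=C(Cl)c1ccccc1
Why: DMAP-catalysed benzoylation (nucleophilic acyl transfer) of the remaining hindered allylic C-4 hydroxyl leaves the C–O bond untouched and so retains configuration.

Step 9
Reactants: 12 acetate dibenzoate acetonide
Product: 13 [(3R,4S,5S,6S)-6-(benzoyloxy)-3,4,5-trihydroxycyclohex-1-en-1-yl]methyl benzoate
Conditions: HCl (1.25 M in MeOH), 0 °C → rt
Reagents that add atoms: none
Why: Acid-catalysed methanolysis should cleave the acetonide by transacetalisation and the acetate by transesterification, whereas conjugated benzoates are known to survive these conditions, so the three ring hydroxyls are freed without the acyl migration that base would cause.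

Step 10
Reactants: 13 triol dibenzoate
Product: 15 [(3R,4S,5S,6S)-5-(acetyloxy)-6-(benzoyloxy)-3,4-dihydroxycyclohex-1-en-1-yl]methyl benzoate, via cyclic orthoacetate 14 (not isolated)
Conditions: MeC(OMe)3 (1.3 equiv), CSA (cat.), MeCN, rt; then 80% aq. AcOH, rt
Reagents that add atoms: trimethyl orthoacetate, CC(OC)(OC)OC; water, O
Why: Only the cis-4,5-diol can close a five-membered cyclic orthoester, and its mild aqueous acid hydrolysis (orthoester opening) should give the ester on the axial oxygen, which is O-5 in the half-chair that keeps the allylic 6-benzoate pseudoaxial to avoid allylic 1,2-strain with the CH2OBz group, leaving O-4 and O-3 free.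

**Compound list**

1 | methyl coumalate (methyl 2-oxo-2H-pyran-5-carboxylate) | COC(=O)C1=COC(=O)C=C1 | starting material
2 | vinylene carbonate (1,3-dioxol-2-one) | O=C1OC=CO1 | starting material
3 | methyl 7,8-(carbonyldioxy)-3-oxo-2-oxabicyclo[2.2.2]oct-5-ene-6-carboxylate (cis-carbonate; racemic, endo/exo mixture, bridgeheads left open) | O=C2O[C@H]1[C@@H](O2)C3C=C(C(=O)OC)C1OC3=O | intermediate
4 | methyl (3aR,7aS)-2-oxo-3a,7a-dihydro-1,3-benzodioxole-5-carboxylate (racemic, drawn as the enantiomer carried on) | O=C2O[C@H]1[C@@H](O2)C=CC(C(=O)OC)=C1 | intermediate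
5 | methyl (3R,4S)-3,4-dihydroxycyclohexa-1,5-diene-1-carboxylate (racemic; not isolated) | O[C@H]1[C@@H](O)C=CC(C(=O)OC)=C1 | intermediate
6 | methyl (3aR,7aS)-2,2-dimethyl-3a,7a-dihydro-1,3-benzodioxole-5-carboxylate (racemic) | CC2(C)O[C@H]1[C@@H](O2)C=CC(C(=O)OC)=C1 | intermediate
7 | [(3aR,7aS)-2,2-dimethyl-3a,7a-dihydro-1,3-benzodioxol-5-yl]methanol (racemic) | CC2(C)O[C@H]1[C@@H](O2)C=CC(CO)=C1 | intermediate
8 | [(3aR,7aS)-2,2-dimethyl-3a,7a-dihydro-1,3-benzodioxol-5-yl]methyl benzoate (racemic) | CC2(C)O[C@H]1[C@@H](O2)C=CC(COC(=O)c3ccccc3)=C1 | intermediate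
9 | [(3aS,4S,7R,7aR)-2,2-dimethyl-3a,4,7,7a-tetrahydro-4,7-epidioxy-1,3-benzodioxol-5-yl]methyl benzoate (peroxide bridge anti to the acetonide; racemic; not isolated) | CC2(C)O[C@H]1[C@@H](O2)[C@H](OO3)C=C(COC(=O)c4ccccc4)[C@@H]13 | intermediate
10 | [(3aR,4S,7R,7aS)-4,7-dihydroxy-2,2-dimethyl-3a,4,7,7a-tetrahydro-1,3-benzodioxol-5-yl]methyl benzoate (racemic) | CC2(C)O[C@H]1[C@@H](O2)[C@H](O)C=C(COC(=O)c3ccccc3)[C@@H]1O | intermediate
11 | [(3aR,4S,7R,7aS)-7-(acetyloxy)-4-hydroxy-2,2-dimethyl-3a,4,7,7a-tetrahydro-1,3-benzodioxol-5-yl]methyl benzoate | CC2(C)O[C@H]1[C@@H](O2)[C@H](OC(C)=O)C=C(COC(=O)c3ccccc3)[C@@H]1O | intermediate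
12 | [(3aR,4S,7R,7aS)-7-(acetyloxy)-4-(benzoyloxy)-2,2-dimethyl-3a,4,7,7a-tetrahydro-1,3-benzodioxol-5-yl]methyl benzoate | CC2(C)O[C@H]1[C@@H](O2)[C@H](OC(C)=O)C=C(COC(=O)c3ccccc3)[C@@H]1OC(=O)c1ccccc1 | intermediate
13 | [(3R,4S,5S,6S)-6-(benzoyloxy)-3,4,5-trihydroxycyclohex-1-en-1-yl]methyl benzoate | O[C@H]1[C@@H](O)[C@H](O)C=C(COC(=O)c2ccccc2)[C@@H]1OC(=O)c1ccccc1 | intermediate
14 | [(3aR,4S,7R,7aS)-4-(benzoyloxy)-7-hydroxy-2-methoxy-2-methyl-3a,4,7,7a-tetrahydro-1,3-benzodioxol-5-yl]methyl benzoate (both epimers at C-2; not isolated) | CC2(OC)O[C@H]1[C@@H](O2)[C@H](O)C=C(COC(=O)c3ccccc3)[C@@H]1OC(=O)c1ccccc1 | intermediate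
15 | [(3R,4S,5S,6S)-5-(acetyloxy)-6-(benzoyloxy)-3,4-dihydroxycyclohex-1-en-1-yl]methyl benzoate | CC(=O)O[C@H]1[C@@H](O)[C@H](O)C=C(COC(=O)c2ccccc2)[C@@H]1OC(=O)c1ccccc1 | target

**Step count and risks**

Total step count: 10. Longest linear sequence: 10 steps (from 1).

Steps most likely to fail:

Step 7. The lipase may discriminate the enantiomers of the cyclitol poorly, may accept the hindered substrate only slowly, or may show the reverse sense, so that the wanted enantiomer is left unacylated. The fallback is a covalent resolution; it sets out from racemic 10 and comes back at 13. Racemic 10 would be esterified at the less hindered C-7 hydroxyl with (S)-O-acetylmandelic acid (DCC, DMAP, CH2Cl2, −20 °C) and the two diastereomeric esters separated by chromatography or crystallisation. The wanted diastereomer, [(3aR,4S,7R,7aS)-7-{[(2S)-2-(acetyloxy)-2-phenylacetyl]oxy}-4-hydroxy-2,2-dimethyl-3a,4,7,7a-tetrahydro-1,3-benzodioxol-5-yl]methyl benzoate F1, would be benzoylated as in step 8 to [(3aR,4S,7R,7aS)-7-{[(2S)-2-(acetyloxy)-2-phenylacetyl]oxy}-4-(benzoyloxy)-2,2-dimethyl-3a,4,7,7a-tetrahydro-1,3-benzodioxol-5-yl]methyl benzoate F2. Acid methanolysis as in step 9 would then take off the acetonide and the mandelate ester together and give 13.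

Step 10. The orthoester may open in the wrong direction if the half-chair with O-5 equatorial is populated, and an open-chain orthoester at O-3 or acetyl migration between the cis oxygens may scramble the acetate. The fallback protects the trans-diol instead; it sets out from 13 and comes back at 15. Butane-2,3-dione, HC(OMe)3 and BF3·OEt2 in MeOH should acetalise only the trans-diequatorial C-3/C-4 diol, giving the 3,4-O-(2,3-dimethoxybutane-2,3-diyl) acetal of 13 F3 with the axial C-5 hydroxyl free. Acetylation (Ac2O, pyridine, DMAP) would give the 5-acetate of that acetal F4, and aqueous CF3CO2H would remove the diacetal to give 15.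

Step 3. Under base, deprotonation at the position vinylogous to the ester may be followed by loss of the neighbouring C–O bond, so that 4 or the transient diol 5 aromatises to a hydroxybenzoate. The fallback removes the ester before the diol is freed; it sets out from 4 and comes back at 7. Excess i-Bu2AlH (CH2Cl2, −78 → 0 °C) would reduce the ester and cleave the carbonate reductively to (1S,2R)-4-(hydroxymethyl)cyclohexa-3,5-diene-1,2-diol F5, which has no activating ester. Me2C(OMe)2 with PPTS in acetone at 0 °C would then close the cis-acetonide (a mixed acetal at the primary hydroxyl falls off on aqueous work-up) and give 7.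

**Further compounds**

F1 | step 7 | [(3aR,4S,7R,7aS)-7-{[(2S)-2-(acetyloxy)-2-phenylacetyl]oxy}-4-hydroxy-2,2-dimethyl-3a,4,7,7a-tetrahydro-1,3-benzodioxol-5-yl]methyl benzoate | CC2(C)O[C@H]1[C@@H](O2)[C@H](OC(=O)[C@@H](OC(C)=O)c3ccccc3)C=C(COC(=O)c4ccccc4)[C@@H]1O
F2 | step 7 | [(3aR,4S,7R,7aS)-7-{[(2S)-2-(acetyloxy)-2-phenylacetyl]oxy}-4-(benzoyloxy)-2,2-dimethyl-3a,4,7,7a-tetrahydro-1,3-benzodioxol-5-yl]methyl benzoate | CC2(C)O[C@H]1[C@@H](O2)[C@H](OC(=O)[C@@H](OC(C)=O)c3ccccc3)C=C(COC(=O)c4ccccc4)[C@@H]1OC(=O)c1ccccc1
F3 | step 10 | 3,4-O-(2,3-dimethoxybutane-2,3-diyl) acetal of 13 (acetal carbons left open) | O[C@H]1[C@@H](O2)[C@H](OC(C)(OC)C2(C)OC)C=C(COC(=O)c3ccccc3)[C@@H]1OC(=O)c1ccccc1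
F4 | step 10 | 5-acetate of the 3,4-O-(2,3-dimethoxybutane-2,3-diyl) acetal of 13 (acetal carbons left open) | CC(=O)O[C@H]1[C@@H](O2)[C@H](OC(C)(OC)C2(C)OC)C=C(COC(=O)c3ccccc3)[C@@H]1OC(=O)c1ccccc1
F5 | step 3 | (1S,2R)-4-(hydroxymethyl)cyclohexa-3,5-diene-1,2-diol (racemic, drawn as the enantiomer carried on) | O[C@H]1[C@@H](O)C=CC(CO)=C1
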